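**Plan**

1. Labels: ring A is the methoxy-enedione ring, Cm its spiro (malonyl) carbon between the two carbonyls, Ck the carbonyl next to C(CH3)2 and Ce the carbonyl next to C(CH3)=. Ring B is the cyclopentane Cm–Cc–Cb–Ca–Cp (Cc carries the isopropyl group, Cb and Ca are CH2, Cp is the pinane spiro carbon, Cq the bridgehead CH beside it).
2. Retrosynthesis: the O–CH3 bond is cut first, then ring A at Ck–C(CH3)2 (Dieckmann) and Ce–CH(CH3) (Claisen). This removes 2-methylpentan-3-one and leaves Cm as a malonate masked as Meldrum's acid. Ring B is then cut at Ca–Cp and Cm–Cc in one operation, and the remaining Cp=Cm double bond leads back to nopinone and Meldrum's acid, hence to (+)-β-pinene.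
3. Feature: in ring B, Cm carries two carbonyl groups, is bonded to the quaternary Cp and lies on the side of the gem-dimethyl bridge, while Cc carries a three-carbon branch. Cm can therefore be installed first as the acceptor carbon of a Cp=Cm alkene, Ca then has to reach Cp from the open face, and the branch on Cc is what an isopropenylcyclopropane leaves behind.
4. Forward order: pinane bicycle (bought) → exocyclic alkylidene Meldrum's acid → ring B by radical [3+2] annulation → hydrogenation → ring A by opening the Meldrum's acid and two C-acylations → O-methylation.
5. Stereochemistry: both bridgeheads come from (+)-β-pinene; Cp from bond formation anti to the gem-dimethyl bridge; Cc from the 5-exo closure (branch trans to Cq); Cm from group-selective opening of the Meldrum's acid at the carbonyl syn to the Cc hydrogen.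

Key step: step 3

Assumption: isopropenylcyclopropane is taken as a purchasable reagent, and the 1,3-dicarbonyl compounds of the late steps are drawn as single tautomers.

**Route**

Step 1
Reactants: 1 (+)-β-pinene, (1R,5R)-6,6-dimethyl-2-methylidenebicyclo[3.1.1]heptane
Product: 3 (1S,5R)-nopinone, via ozonide 2 (not isolated)
Conditions: O3, CH2Cl2, −78 °C; then PPh3, −78 °C to rt
Reagents that add atoms: ozone, O=[O+][O-]
Why: Ozonolysis of the exocyclic 1,1-disubstituted alkene with reductive work-up removes only the methylidene carbon, so the ketone keeps both bridgehead configurations of 1 and no new stereocenter arises.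

Step 2
Reactants: 3 (1S,5R)-nopinone; 4 Meldrum's acid (2,2-dimethyl-1,3-dioxane-4,6-dione)
Product: 5 pinane alkylidene Meldrum's acid, 5-(6,6-dimethylbicyclo[3.1.1]hept-2-ylidene)-2,2-dimethyl-1,3-dioxane-4,6-dione with the bridgeheads of 1
Conditions: TiCl4 (2 equiv), pyridine (4 equiv), THF, 0 °C to rt
Reagents that add atoms: none
Why: Knoevenagel condensation under TiCl4–pyridine activation is the standard entry to ketone-derived alkylidene Meldrum's acids; the Meldrum's end of the alkene is symmetric, so neither alkene isomers nor a new stereocenter can form.

Step 3
Reactants: 5 pinane alkylidene Meldrum's acid; 6 isopropenylcyclopropane (2-cyclopropylpropene)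
Product: 7 dispiro Meldrum's acid with ring B closed, isopropenyl on Cc trans to Cq, Ca anti to the gem-dimethyl bridge
Conditions: 6 (5 equiv, in portions), PhSSPh (0.2 equiv), hν (365 nm), degassed benzene, 25 °C
Reagents that add atoms: none
Why: Light splits PhSSPh into PhS radicals, one of which adds to the CH2 end of 6; the tertiary cyclopropylcarbinyl radical opens to the primary homoallyl radical PhSCH2C(CH3)=CHCH2CH2•, whose terminal carbon (Ca) adds to the β-carbon Cp of 5, the radical then sits on Cm between the two carbonyls, attacks the CH of the allyl sulfide (Cc), and β-scission of the C–S bond returns PhS• and leaves the isopropenyl group. The closest known reaction is the thiyl-radical-catalysed [3+2] annulation of vinylcyclopropanes with electron-poor alkenes. Ring B closes in the 5-exo-trig mode, which gives a tertiary radical that can only fragment to the alkene. Cp is controlled by the pinane cage: the gem-dimethyl bridge covers one face of the exocyclic alkene, so Ca bonds from the other face and Cm is left syn to that bridge. Cc is controlled in the chair-like transition state of the 5-exo closure, where the forming branch avoids the bridgehead Cq and the bridge behind it and ends up trans to Cq. The step needs the nucleophilic primary radical to choose 5 over 6 and the disulfide, which the two carbonyl groups on the alkene should secure by polarity matching, and because no radical is ever centred on Cp or Cq the cyclobutane stays closed.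

Step 4
Reactants: 7 dispiro Meldrum's acid with isopropenyl on Cc
Product: 8 dispiro Meldrum's acid with isopropyl on Cc
Conditions: H2 (1 atm), PtO2 (5 mol%), EtOAc, rt
Reagents that add atoms: none
Why: Heterogeneous hydrogenation of a 1,1-disubstituted alkene is fast while the Meldrum's acid and the cyclobutane are inert, and platinum is chosen over palladium because it moves the double bond less readily toward Cc, whose configuration must be kept; the isopropyl carbon is not stereogenic.

Step 5
Reactants: 8 dispiro Meldrum's acid with isopropyl on Cc
Product: 9 half ester, Cm bearing CO2CH3 (Ck) syn to the Cc hydrogen and CO2H (Ce) syn to the isopropyl group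
Conditions: NaOMe (1.5 equiv), MeOH/THF, 0 °C to rt; then cold 1 M HCl
Reagents that add atoms: sodium methoxide, [Na+].[O-]C
Why: Alcoholysis of a 5,5-disubstituted Meldrum's acid (acyl substitution with loss of acetone) stops after one event because the second carbonyl becomes a carboxylate, and the choice between the two diastereotopic carbonyls should follow the approach path: the one on the face of ring B that carries the Cc hydrogen is reached over that hydrogen, while its partner sits between the cis isopropyl group and the pinane CH2 next to Cp, which fixes Cm.

Step 6
Reactants: 9 half ester; 10 2-methylpentan-3-one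
Product: 13 diketone ester, via acid chloride 11 (not isolated), via lithium enolate 12 (not isolated)
Conditions: (COCl)2, DMF (cat.), CH2Cl2, 0 °C to rt, evaporate; separately 10 (2.3 equiv), LiN(iPr)2 (2.2 equiv), THF, −78 °C; add 11, −78 to −20 °C; then 1 M HCl
Reagents that add atoms: none
Why: Crossed Claisen C-acylation of a preformed ketone lithium enolate by an acid chloride: the amide base deprotonates 10 at its CH2 group, the hindered but highly electrophilic acid chloride has no α-hydrogen and reacts far faster than the methyl ester on the same carbon, and the second equivalent of enolate is consumed by the acidic product; Cm is untouched and the new CH(CH3) centre is an enolisable position of no consequence.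

Step 7
Reactants: 13 diketone ester, Ce(=O)–CH(CH3)–C(=O)–CH(CH3)2 with CO2CH3 at Ck
Product: 14 spiro triketone with ring A closed, drawn as the enol (the target with OH in place of OCH3)
Conditions: LiN(iPr)2 (3.2 equiv), THF, −78 to 25 °C; then 1 M HCl
Reagents that add atoms: none
Why: Dieckmann-type intramolecular Claisen condensation through the diketone dianion: once the central CH(CH3) is deprotonated, the only remaining acidic C–H is that of the isopropyl group, and this γ-carbanion attacks the Ck methyl ester in a six-membered closure that is pulled forward by formation of the stabilised triketone enolate; no stereocenter is created or touched.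

Step 8
Reactants: 14 spiro triketone (enol)
Product: 15 target, methyl enol ether
Conditions: Me2SO4 (1.5 equiv), K2CO3 (2 equiv), acetone, 56 °C
Reagents that add atoms: dimethyl sulfate, COS(=O)(=O)OC
Why: O-Alkylation of a vinylogous acid with a hard methylating agent; of the two enolate oxygens the one flanked by C(CH3)2 and C(CH3)= is accessible, whereas the oxygen on Ce is buried beside the spiro carbon Cm and the cis isopropyl group, so the enol ether of the target should prevail and Ce stays a carbonyl.

**Compound list**

1 | (+)-β-pinene, (1R,5R)-6,6-dimethyl-2-methylidenebicyclo[3.1.1]heptane | C=C1CC[C@@H]2C[C@H]1C2(C)C | starting material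
2 | β-pinene ozonide, spiro-1,2,4-trioxolane on carbon 2 of the pinane (either configuration at the trioxolane spiro carbon) | C1OC2(OO1)CC[C@@H]1C[C@H]2C1(C)C | intermediate
3 | (1S,5R)-nopinone, 6,6-dimethylbicyclo[3.1.1]heptan-2-one | O=C1CC[C@@H]2C[C@H]1C2(C)C | intermediate
4 | Meldrum's acid, 2,2-dimethyl-1,3-dioxane-4,6-dione | CC1(C)OC(=O)CC(=O)O1 | starting material
5 | pinane alkylidene Meldrum's acid, 5-(6,6-dimethylbicyclo[3.1.1]hept-2-ylidene)-2,2-dimethyl-1,3-dioxane-4,6-dione, bridgeheads as in 1 | CC1(C)OC(=O)C(C(=O)O1)=C1CC[C@@H]2C[C@H]1C2(C)C | intermediate
6 | isopropenylcyclopropane (2-cyclopropylpropene) | CC(=C)C1CC1 | starting material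
7 | dispiro Meldrum's acid: cyclopentane ring B spiro-fused at Cm to the dioxanedione and at Cp to the pinane, Ca anti to the gem-dimethyl bridge, isopropenyl on Cc trans to Cq | CC1(C)OC(=O)C2(C(=O)O1)[C@@H](C(C)=C)CC[C@@]21CC[C@@H]2C[C@H]1C2(C)C | intermediate
8 | dispiro Meldrum's acid as 7 with isopropyl on Cc | CC1(C)OC(=O)C2(C(=O)O1)[C@@H](C(C)C)CC[C@@]21CC[C@@H]2C[C@H]1C2(C)C | intermediate
9 | half ester: Cm carries CO2CH3 (Ck, syn to the Cc hydrogen) and CO2H (Ce, syn to isopropyl) | OC(=O)[C@@]2(C(=O)OC)[C@@H](C(C)C)CC[C@@]21CC[C@@H]2C[C@H]1C2(C)C | intermediate
10 | 2-methylpentan-3-one | CCC(=O)C(C)C | starting material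
11 | acid chloride of 9 (COCl at Ce, CO2CH3 at Ck) | ClC(=O)[C@@]2(C(=O)OC)[C@@H](C(C)C)CC[C@@]21CC[C@@H]2C[C@H]1C2(C)C | intermediate
12 | lithium enolate of 10 at the CH2 carbon, lithium 2-methylpent-3-en-3-olate (enolate geometry not defined) | [Li+].[O-]C(=CC)C(C)C | intermediate
13 | diketone ester: Ce(=O)–CH(CH3)–C(=O)–CH(CH3)2 on Cm with CO2CH3 at Ck (CH(CH3) epimers and enol forms) | CC(C)C(=O)C(C)C(=O)[C@@]2(C(=O)OC)[C@@H](C(C)C)CC[C@@]21CC[C@@H]2C[C@H]1C2(C)C | intermediate
14 | spiro triketone with ring A closed, drawn as the enol with OH on the carbon between C(CH3)2 and C(CH3)= | OC1=C(C)C(=O)[C@@]2(C(=O)C1(C)C)[C@@H](C(C)C)CC[C@@]21CC[C@@H]2C[C@H]1C2(C)C | intermediate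
15 | target CNP0307059.1, methyl enol ether of 14 | COC1=C(C)C(=O)[C@@]2(C(=O)C1(C)C)[C@@H](C(C)C)CC[C@@]21CC[C@@H]2C[C@H]1C2(C)C | target

**Count and risks**

Total steps: 8. Longest linear sequence: 8 steps (1 to 15); 4, 6 and 10 are bought and enter in steps 2, 3 and 6.

Steps most likely to fail:

Step 3. The chain may stall because the primary radical adds too slowly to the fully substituted carbon Cp, so that oligomerisation of the vinylcyclopropane or trapping by the disulfide takes over. The fallback sets out from 5 and rejoins the route at 7, making the same two bonds one after the other. 4-Methylpent-3-enylmagnesium bromide F1 (prepared from 5-bromo-2-methylpent-2-ene and Mg in THF) is added to 5 with catalytic CuBr·SMe2 at −40 °C. Conjugate addition to the alkylidene Meldrum's acid, again anti to the gem-dimethyl bridge, should give the monosubstituted Meldrum's acid F2, in which the Ca–Cp bond already exists. Oxidative radical cyclisation of F2 with Mn(OAc)3 and Cu(OAc)2 in acetic acid then generates the Cm radical from the acidic C–H and closes ring B 5-exo onto the trisubstituted alkene. Divalent copper turns the tertiary radical into the isopropenyl group, which gives 7.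

Step 5. Methoxide may attack the carbonyl syn to the isopropyl group as well as, or instead of, the intended one; such poor or reversed group selectivity would invert Cm relative to Cc in everything that follows. The fallback sets out from 8 and rejoins the route at 14 by reversing the order of the two C-acylations, so that the other half ester leads to the same Cm configuration. The half ester with exchanged functions F3 (CO2H syn to the Cc hydrogen, CO2CH3 syn to isopropyl), which should be separable from 9 by chromatography, is converted into its acid chloride F4 with (COCl)2 and catalytic DMF. F4 is C-acylated under ZnCl2 mediation by the tetrasubstituted silyl enol ether F5, made from 10 with Me3SiCl, NaI and Et3N in MeCN (more substituted isomer). This gives the 2,2-dimethyl-1,3-diketone F6, in which the Ck–C(CH3)2 bond already exists. LiN(iPr)2 then forms the ethyl ketone enolate, which closes ring A by Dieckmann attack on the Ce methyl ester and delivers 14.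

Step 7. The diketone enolate may acylate on oxygen (closure to a six-membered enol lactone), or the tertiary γ-carbanion may fail to form or to reach the hindered ester. The fallback sets out from 13 and rejoins the route at 15. 13 is O-methylated first (Me2SO4, K2CO3, acetone) at the less hindered isobutyryl oxygen to give the β-methoxy enone F7. With the enol oxygen capped, KN(SiMe3)2 in THF can only remove the γ-hydrogen of the isopropyl group. The dienolate closes onto the Ck methyl ester in a vinylogous Dieckmann condensation and gives 15 directly, which also settles the position of the methoxy group.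

**Further compounds**

F1 | step 3 | 4-methylpent-3-enylmagnesium bromide | CC(C)=CCC[Mg]Br
F2 | step 3 | Meldrum's acid bearing on its ring CH carbon a 6,6-dimethylbicyclo[3.1.1]hept-2-yl group whose carbon 2 also carries the 4-methylpent-3-enyl chain (chain anti to the gem-dimethyl bridge) | CC1(C)OC(=O)C(C(=O)O1)[C@@]1(CCC=C(C)C)CC[C@@H]2C[C@H]1C2(C)C
F3 | step 5 | half ester with exchanged functions: CO2H at Ck (syn to the Cc hydrogen), CO2CH3 at Ce (syn to isopropyl) | COC(=O)[C@@]2(C(O)=O)[C@@H](C(C)C)CC[C@@]21CC[C@@H]2C[C@H]1C2(C)C
F4 | step 5 | acid chloride of F3 (COCl at Ck) | COC(=O)[C@@]2(C(Cl)=O)[C@@H](C(C)C)CC[C@@]21CC[C@@H]2C[C@H]1C2(C)C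
F5 | step 5 | 2-methyl-3-(trimethylsilyloxy)pent-2-ene | CCC(O[Si](C)(C)C)=C(C)C
F6 | step 5 | 2,2-dimethyl-1,3-diketone ester: Ck(=O)–C(CH3)2–C(=O)–CH2CH3 on Cm with CO2CH3 at Ce | COC(=O)[C@@]2(C(=O)C(C)(C)C(=O)CC)[C@@H](C(C)C)CC[C@@]21CC[C@@H]2C[C@H]1C2(C)C
F7 | step 7 | β-methoxy enone ester: Ce(=O)–C(CH3)=C(OCH3)–CH(CH3)2 on Cm with CO2CH3 at Ck (enol ether geometry not defined) | COC(C(C)C)=C(C)C(=O)[C@@]2(C(=O)OC)[C@@H](C(C)C)CC[C@@]21CC[C@@H]2C[C@H]1C2(C)C
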